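Everything rests on growing the methoxy-bearing naphthalene ring (C5'–C8') onto a finished isoquinoline half instead of joining two arenes. In that ring O-5' and the C7 aryl group at C8' stand para to each other, each on a carbon bonded to a fusion atom (C4a', C8a'), and O-4' flanks C4a'. This is the signature of a 3-alkoxyaryne that takes a carbon nucleophile at its far carbon and an acyl group at its near one. One operation forms C8'–C8a' and C5'–C4a', closes the ring and lets the crowded axis arise from an sp3 carbon. The precursor is an (E)-4-aryl-N,N-diethylbut-2-enamide whose aryl group carries the ketal-masked acetyl group and the (S)-dibenzylaminopropyl chain.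

Key step: step 12

Assumption: the SMILES defines only C3 as (S) and leaves the C7–C8' axis undefined, so no axial control is attempted and either atropisomer or their mixture counts as the target.

Step 1
Reactants: 1 1-bromo-3,5-dimethoxybenzene; 2 (R)-propylene oxide
Product: 4 (2R)-1-(3,5-dimethoxyphenyl)propan-2-ol, via 3,5-dimethoxyphenylmagnesium bromide 3 (not isolated)
Conditions: Mg, THF, 40 °C; then CuI (10 mol %), 2 (1.2 equiv), −30 °C to 0 °C
Reagents that add atoms: none
Why: Copper-catalysed Grignard opening of a terminal epoxide is an SN2 attack at the unsubstituted carbon, so the oxygen-bearing stereocentre of 2 is not touched and appears in 4 as (R).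

Step 2
Reactants: 4 (2R)-1-(3,5-dimethoxyphenyl)propan-2-ol
Product: 7 (2S)-1-(3,5-dimethoxyphenyl)propan-2-amine, via (S)-azide 5 (not isolated), via iminophosphorane 6 (not isolated)
Conditions: PPh3, DIAD, (PhO)2P(O)N3, THF, 0 °C to rt; then PPh3, 50 °C; then H2O, 50 °C
Reagents that add atoms: diphenylphosphoryl azide, [N-]=[N+]=NP(=O)(Oc1ccccc1)Oc1ccccc1
Why: The Mitsunobu reaction with azide displaces the activated secondary alcohol with inversion and thereby sets the (S) configuration of C3, and the Staudinger reduction in the same flask turns azide 5 through iminophosphorane 6 into the amine without touching that centre.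

Step 3
Reactants: 7 (2S)-1-(3,5-dimethoxyphenyl)propan-2-amine
Product: 8 (2S)-N,N-dibenzyl-1-(3,5-dimethoxyphenyl)propan-2-amine
Conditions: BnBr (2.3 equiv), K2CO3, MeCN, 80 °C
Reagents that add atoms: benzyl bromide, BrCc1ccccc1
Why: Double SN2 N-alkylation gives a tertiary amine without N–H that withstands Lewis acids, heat and lithium amides and cannot condense with the ketone introduced next.

Step 4
Reactants: 8 (2S)-N,N-dibenzyl-1-(3,5-dimethoxyphenyl)propan-2-amine
Product: 9 1-{2-[(2S)-2-(dibenzylamino)propyl]-4,6-dimethoxyphenyl}ethan-1-one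
Conditions: AlCl3 (3 equiv), then AcCl (1.3 equiv), CH2Cl2, −10 °C to rt
Reagents that add atoms: acetyl chloride, CC(=O)Cl
Why: Friedel–Crafts acylation of the resorcinol diether takes the position para to one methoxy group and ortho to the other (future C8a) because the site between the two methoxy groups is more crowded, the amine is shielded as its AlCl3 complex, and partial chelation-driven loss of the neighbouring O-methyl group does no harm since step 5 removes both.

Step 5
Reactants: 9 1-{2-[(2S)-2-(dibenzylamino)propyl]-4,6-dimethoxyphenyl}ethan-1-one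
Product: 10 1-{2-[(2S)-2-(dibenzylamino)propyl]-4,6-dihydroxyphenyl}ethan-1-one
Conditions: BBr3 (5 equiv), CH2Cl2, −78 °C to rt; then H2O
Reagents that add atoms: none
Why: BBr3 ether cleavage frees both phenols, which is necessary because a chelation-guided mono-cleavage would expose O-8, the very oxygen that has to stay methylated in the target.

Step 6
Reactants: 10 1-{2-[(2S)-2-(dibenzylamino)propyl]-4,6-dihydroxyphenyl}ethan-1-one
Product: 11 1-{4-(allyloxy)-2-[(2S)-2-(dibenzylamino)propyl]-6-hydroxyphenyl}ethan-1-one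
Conditions: allyl bromide (1.05 equiv), K2CO3, acetone, 56 °C
Reagents that add atoms: allyl bromide, C=CCBr
Why: Williamson etherification picks O-6 because the O-8 hydroxyl is tied up in a strong hydrogen bond to the acetyl oxygen and is much less nucleophilic.

Step 7
Reactants: 11 1-{4-(allyloxy)-2-[(2S)-2-(dibenzylamino)propyl]-6-hydroxyphenyl}ethan-1-one
Product: 13 1-{3-allyl-6-[(2S)-2-(dibenzylamino)propyl]-2,4-dihydroxyphenyl}ethan-1-one, via ortho-dienone 12 (not isolated)
Conditions: PhNEt2, 200 °C, sealed tube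
Reagents that add atoms: none
Why: The aromatic Claisen rearrangement, a [3,3]-sigmatropic shift followed by tautomerisation of dienone 12, sends the allyl group to C7 as it does in chelated 4-allyloxy-2-hydroxyacetophenones, since the hydrogen-bonded ring gives the C6–C7 bond more double-bond character and C5 is shielded by the side chain, and it thus avoids an electrophilic halogenation that would favour C5.

Step 8
Reactants: 13 1-{3-allyl-6-[(2S)-2-(dibenzylamino)propyl]-2,4-dihydroxyphenyl}ethan-1-one
Product: 15 1-{3-allyl-4-(benzyloxy)-6-[(2S)-2-(dibenzylamino)propyl]-2-methoxyphenyl}ethan-1-one, via 6-O-benzyl phenol 14 (not isolated)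
Conditions: BnBr (1.0 equiv), K2CO3, DMF, rt; then MeI (1.5 equiv), 45 °C
Reagents that add atoms: benzyl bromide, BrCc1ccccc1; iodomethane, CI
Why: Two Williamson etherifications in one flask use the same chelation bias, the free O-6 hydroxyl being benzylated at room temperature before the hydrogen-bonded O-8 hydroxyl is methylated under warmer conditions with a small excess of MeI that spares the hindered tertiary amine.

Step 9
Reactants: 15 1-{3-allyl-4-(benzyloxy)-6-[(2S)-2-(dibenzylamino)propyl]-2-methoxyphenyl}ethan-1-one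
Product: 16 (2S)-1-[4-allyl-5-(benzyloxy)-3-methoxy-2-(2-methyl-1,3-dioxolan-2-yl)phenyl]-N,N-dibenzylpropan-2-amine
Conditions: HOCH2CH2OH (10 equiv), HC(OEt)3 (3 equiv), TsOH·H2O (1.3 equiv), toluene, 80 °C
Reagents that add atoms: ethylene glycol, OCCO
Why: Acid-catalysed ketalisation with an orthoester as water scavenger masks the enolisable acetyl group against the lithium amide of step 12 and keeps it apart from the amine in step 14, the amine travelling as its tosylate salt while benzyl ether and allyl group are inert to TsOH.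

Step 10
Reactants: 16 (2S)-1-[4-allyl-5-(benzyloxy)-3-methoxy-2-(2-methyl-1,3-dioxolan-2-yl)phenyl]-N,N-dibenzylpropan-2-amine; 17 N,N-diethylacrylamide
Product: 18 (2E)-4-{6-(benzyloxy)-4-[(2S)-2-(dibenzylamino)propyl]-2-methoxy-3-(2-methyl-1,3-dioxolan-2-yl)phenyl}-N,N-diethylbut-2-enamide
Conditions: 17 (3 equiv), second-generation Hoveyda–Grubbs catalyst (5 mol %), 1,4-benzoquinone (10 mol %), CH2Cl2, 40 °C
Reagents that add atoms: none
Why: Olefin cross-metathesis of a readily dimerising allylarene with an electron-poor acrylamide favours the cross product and gives the E-alkene under thermodynamic control, and benzoquinone suppresses ruthenium hydride migration of the allyl double bond.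

Step 11
Reactants: 19 2-bromo-5-methylphenol
Product: 20 2-(benzyloxy)-1-bromo-4-methylbenzene
Conditions: BnBr, K2CO3, acetone, 56 °C
Reagents that add atoms: benzyl bromide, BrCc1ccccc1
Why: Williamson etherification of the phenol gives a base-stable ether that leaves in the same hydrogenolysis as the other benzyl groups.

Step 12
Reactants: 18 (2E)-4-{6-(benzyloxy)-4-[(2S)-2-(dibenzylamino)propyl]-2-methoxy-3-(2-methyl-1,3-dioxolan-2-yl)phenyl}-N,N-diethylbut-2-enamide; 20 2-(benzyloxy)-1-bromo-4-methylbenzene
Product: 24 4-{6-(benzyloxy)-4-[(2S)-2-(dibenzylamino)propyl]-2-methoxy-3-(2-methyl-1,3-dioxolan-2-yl)phenyl}-8-(benzyloxy)-6-methylnaphthalen-1-ol, via lithium dienolate 21 (not isolated), via 3-(benzyloxy)-5-methylbenzyne 22 (not isolated), via 4-aryl-4H-naphthalen-1-one 23 (not isolated)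
Conditions: LiTMP (4.5 equiv, from TMPH and n-BuLi), THF, −78 °C; then 20 (2.5 equiv, slow addition), −78 °C to rt; then H2O
Reagents that add atoms: none
Why: Proposed new method: LiTMP removes a doubly activated proton at C-4 of the butenamide chain of 18 to give dienolate 21 and, on warming, the ring proton next to bromine in 20, so that loss of LiBr releases aryne 22. The aryl-bearing γ-carbon of 21, reacting from the s-cis conformer that places the new C6'=C7' bond cis, bonds to the aryne carbon remote from the benzyloxy group (C8a'), the aryl anion left at C4a' closes the one new ring by 6-exo-trig addition to the amide carbonyl, and loss of LiNEt2 gives 23, which is deprotonated at C8' and aromatises to the naphtholate of 24. The closest known reaction type is the annulation of 3-alkoxyarynes with lithium dienolates of crotonic and senecioic diethylamides to 8-alkoxy-1-naphthols; new here is a γ-carbon that already carries a 2,6-dialkoxyaryl group, a substrate class not yet shown. The step needs regioselective addition to 22, which the substrate secures because the σ-withdrawing oxygen next to the strained bond makes the distal carbon electrophilic and stabilises the charge building up beside it, and because the bulky nucleophile also prefers that open carbon. It further needs γ- over α-attack, favoured by the benzylic delocalisation of the charge and by the irreversible ring closure that only the γ-adduct can undergo. No stereocentre is created, C3 lies far from any acidic site and is untouched, and the C7–C8' axis forms without control.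

Step 13
Reactants: 24 4-{6-(benzyloxy)-4-[(2S)-2-(dibenzylamino)propyl]-2-methoxy-3-(2-methyl-1,3-dioxolan-2-yl)phenyl}-8-(benzyloxy)-6-methylnaphthalen-1-ol
Product: 25 (2S)-N,N-dibenzyl-1-{5-(benzyloxy)-4-[5-(benzyloxy)-4-methoxy-7-methylnaphthalen-1-yl]-3-methoxy-2-(2-methyl-1,3-dioxolan-2-yl)phenyl}propan-2-amine
Conditions: MeI (1.2 equiv), K2CO3, DMF, rt
Reagents that add atoms: iodomethane, CI
Why: Williamson etherification of the naphtholate fixes the 5'-methoxy group, and a near-stoichiometric charge of MeI at room temperature leaves the hindered amine alone.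

Step 14
Reactants: 25 (2S)-N,N-dibenzyl-1-{5-(benzyloxy)-4-[5-(benzyloxy)-4-methoxy-7-methylnaphthalen-1-yl]-3-methoxy-2-(2-methyl-1,3-dioxolan-2-yl)phenyl}propan-2-amine
Product: 28 (3S)-7-(5-hydroxy-4-methoxy-7-methylnaphthalen-1-yl)-8-methoxy-1,3-dimethyl-3,4-dihydroisoquinolin-6-ol, via amino ketal 26 (not isolated), via amino ketone 27 (not isolated)
Conditions: H2 (1 atm), Pd(OH)2/C, EtOH–EtOAc, rt; filter; then 1 M aq HCl, THF, rt; then NaHCO3 to pH 8
Reagents that add atoms: none
Why: Catalytic hydrogenolysis removes the two O-benzyl and two N-benzyl groups while the ketal keeps carbonyl and amine apart so that no reducible imine exists under hydrogen, and after filtration acid hydrolysis of the ketal and neutralisation let the primary amine of 27 condense with the acetyl group to the six-membered cyclic imine with C3 unchanged.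

Compound list
1 | 1-bromo-3,5-dimethoxybenzene | COc1cc(Br)cc(OC)c1 | starting material
2 | (R)-propylene oxide | C[C@@H]1CO1 | starting material
3 | 3,5-dimethoxyphenylmagnesium bromide | COc1cc([Mg]Br)cc(OC)c1 | intermediate
4 | (2R)-1-(3,5-dimethoxyphenyl)propan-2-ol | COc1cc(OC)cc(C[C@@H](C)O)c1 | intermediate
5 | 1-[(2S)-2-azidopropyl]-3,5-dimethoxybenzene | COc1cc(OC)cc(C[C@H](C)N=[N+]=[N-])c1 | intermediate
6 | (2S)-1-(3,5-dimethoxyphenyl)-N-(triphenyl-λ5-phosphanylidene)propan-2-amine | COc1cc(OC)cc(C[C@H](C)N=P(c2ccccc2)(c2ccccc2)c2ccccc2)c1 | intermediate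
7 | (2S)-1-(3,5-dimethoxyphenyl)propan-2-amine | COc1cc(OC)cc(C[C@H](C)N)c1 | intermediate
8 | (2S)-N,N-dibenzyl-1-(3,5-dimethoxyphenyl)propan-2-amine | COc1cc(OC)cc(C[C@H](C)N(Cc2ccccc2)Cc2ccccc2)c1 | intermediate
9 | 1-{2-[(2S)-2-(dibenzylamino)propyl]-4,6-dimethoxyphenyl}ethan-1-one | COc1cc(OC)c(C(C)=O)c(C[C@H](C)N(Cc2ccccc2)Cc2ccccc2)c1 | intermediate
10 | 1-{2-[(2S)-2-(dibenzylamino)propyl]-4,6-dihydroxyphenyl}ethan-1-one | CC(=O)c1c(O)cc(O)cc1C[C@H](C)N(Cc1ccccc1)Cc1ccccc1 | intermediate
11 | 1-{4-(allyloxy)-2-[(2S)-2-(dibenzylamino)propyl]-6-hydroxyphenyl}ethan-1-one | C=CCOc1cc(O)c(C(C)=O)c(C[C@H](C)N(Cc2ccccc2)Cc2ccccc2)c1 | intermediate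
12 | 4-acetyl-6-allyl-3-[(2S)-2-(dibenzylamino)propyl]-5-hydroxycyclohexa-2,4-dien-1-one (ortho-dienone, allyl-bearing carbon unassigned) | C=CCC1C(=O)C=C(C[C@H](C)N(Cc2ccccc2)Cc2ccccc2)C(C(C)=O)=C1O | intermediate
13 | 1-{3-allyl-6-[(2S)-2-(dibenzylamino)propyl]-2,4-dihydroxyphenyl}ethan-1-one | C=CCc1c(O)cc(C[C@H](C)N(Cc2ccccc2)Cc2ccccc2)c(C(C)=O)c1O | intermediate
14 | 1-{3-allyl-4-(benzyloxy)-6-[(2S)-2-(dibenzylamino)propyl]-2-hydroxyphenyl}ethan-1-one | C=CCc1c(OCc2ccccc2)cc(C[C@H](C)N(Cc2ccccc2)Cc2ccccc2)c(C(C)=O)c1O | intermediate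
15 | 1-{3-allyl-4-(benzyloxy)-6-[(2S)-2-(dibenzylamino)propyl]-2-methoxyphenyl}ethan-1-one | C=CCc1c(OCc2ccccc2)cc(C[C@H](C)N(Cc2ccccc2)Cc2ccccc2)c(C(C)=O)c1OC | intermediate
16 | (2S)-1-[4-allyl-5-(benzyloxy)-3-methoxy-2-(2-methyl-1,3-dioxolan-2-yl)phenyl]-N,N-dibenzylpropan-2-amine | C=CCc1c(OCc2ccccc2)cc(C[C@H](C)N(Cc2ccccc2)Cc2ccccc2)c(C2(C)OCCO2)c1OC | intermediate
17 | N,N-diethylacrylamide | C=CC(=O)N(CC)CC | starting material
18 | (2E)-4-{6-(benzyloxy)-4-[(2S)-2-(dibenzylamino)propyl]-2-methoxy-3-(2-methyl-1,3-dioxolan-2-yl)phenyl}-N,N-diethylbut-2-enamide | COc1c(C2(C)OCCO2)c(C[C@H](C)N(Cc2ccccc2)Cc2ccccc2)cc(OCc2ccccc2)c1C/C=C/C(=O)N(CC)CC | intermediate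
19 | 2-bromo-5-methylphenol | Cc1ccc(Br)c(O)c1 | starting material
20 | 2-(benzyloxy)-1-bromo-4-methylbenzene | Cc1ccc(Br)c(OCc2ccccc2)c1 | intermediate
21 | lithium dienolate of 18 | CCN(CC)C([O-])=CC=Cc1c(OC)c(C2(C)OCCO2)c(C[C@H](C)N(Cc2ccccc2)Cc2ccccc2)cc1OCc1ccccc1.[Li+] | intermediate
22 | 3-(benzyloxy)-5-methylbenzyne | CC1=CC#CC(OCc2ccccc2)=C1 | intermediate
23 | 4-aryl-8-(benzyloxy)-6-methylnaphthalen-1(4H)-one (aryl as in 18, C4 unassigned) | COc1c(C2(C)OCCO2)c(C[C@H](C)N(Cc2ccccc2)Cc2ccccc2)cc(OCc2ccccc2)c1C1C=CC(=O)c2c(OCc3ccccc3)cc(C)cc21 | intermediate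
24 | 4-{6-(benzyloxy)-4-[(2S)-2-(dibenzylamino)propyl]-2-methoxy-3-(2-methyl-1,3-dioxolan-2-yl)phenyl}-8-(benzyloxy)-6-methylnaphthalen-1-ol | COc1c(C2(C)OCCO2)c(C[C@H](C)N(Cc2ccccc2)Cc2ccccc2)cc(OCc2ccccc2)c1-c1ccc(O)c2c(OCc3ccccc3)cc(C)cc12 | intermediate
25 | (2S)-N,N-dibenzyl-1-{5-(benzyloxy)-4-[5-(benzyloxy)-4-methoxy-7-methylnaphthalen-1-yl]-3-methoxy-2-(2-methyl-1,3-dioxolan-2-yl)phenyl}propan-2-amine | COc1c(C2(C)OCCO2)c(C[C@H](C)N(Cc2ccccc2)Cc2ccccc2)cc(OCc2ccccc2)c1-c1ccc(OC)c2c(OCc3ccccc3)cc(C)cc12 | intermediate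
26 | 8-{4-[(2S)-2-aminopropyl]-6-hydroxy-2-methoxy-3-(2-methyl-1,3-dioxolan-2-yl)phenyl}-5-methoxy-3-methylnaphthalen-1-ol | COc1c(C2(C)OCCO2)c(C[C@H](C)N)cc(O)c1-c1ccc(OC)c2c(O)cc(C)cc12 | intermediate
27 | 1-{6-[(2S)-2-aminopropyl]-4-hydroxy-3-(5-hydroxy-4-methoxy-7-methylnaphthalen-1-yl)-2-methoxyphenyl}ethan-1-one | COc1c(C(C)=O)c(C[C@H](C)N)cc(O)c1-c1ccc(OC)c2c(O)cc(C)cc12 | intermediate
28 | (3S)-7-(5-hydroxy-4-methoxy-7-methylnaphthalen-1-yl)-8-methoxy-1,3-dimethyl-3,4-dihydroisoquinolin-6-ol | COc1c2c(cc(O)c1-c1ccc(OC)c3c(O)cc(C)cc13)C[C@H](C)N=C2C | target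

Total step count: 14. Longest linear sequence: 13 (steps 1 to 10 and 12 to 14); step 11 is a one-step branch.

Steps most likely to fail

Step 12. Steric shielding of the γ-carbon may slow its addition. The aryne would then be consumed by the amide base, by the tertiary amine or by naphtholate already formed. Attack through the α-carbon, or protonation of the aryl anion before ring closure, would also divert material.
Fallback (known chemistry only; sets out from 10 and 20, returns at 25): the biaryl bond is made by Suzuki–Miyaura coupling. Diol 10 is iodinated between its two hydroxyl groups (I2, HIO3, aqueous EtOH), the position known to be taken in chelated 2,4-dihydroxyacetophenones, to give 7-iodo diol F1. Benzylation at O-6 gives iodo phenol F2, methylation at O-8 gives iodo ketone F3, and ketalisation as in step 9 gives iodo ketal F4. In parallel, commercial (E)-N,N-diethylbut-2-enamide is converted with LDA into crotonamide lithium dienolate F5. This is annulated with aryne 22 released from 20, the established unhindered form of the reaction, to 8-(benzyloxy)-6-methylnaphthalen-1-ol F6. NBS in MeCN brominates para to the hydroxyl group to give bromonaphthol F7, MeI with K2CO3 gives bromonaphthyl methyl ether F8, and Miyaura borylation (B2pin2, PdCl2(dppf), KOAc, dioxane) gives pinacol boronate F9. Coupling of F4 with F9 (Pd(OAc)2, SPhos, K3PO4, toluene–water, 100 °C) gives 25.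

Step 9. Addition of the diol to a carbonyl group twisted out of plane and flanked by two ortho substituents may be slow and the equilibrium unfavourable. Prolonged heating in acid could start protodeacylation of the electron-rich ring.
Fallback (sets out from 15, returns at 16): the dioxolane is built from the carbonyl oxygen outwards by the Lewis-acid-catalysed addition of an epoxide to a ketone (oxirane, BF3·OEt2 with one extra equivalent for the amine, CH2Cl2, 0 °C). The exposed carbonyl oxygen opens the activated oxirane, and the tethered alkoxide closes on the oxocarbenium ion. The crowded carbon is therefore attacked only intramolecularly and no water equilibrium is involved. This fallback passes through no new compound (F0).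

Step 10. The ruthenium catalyst may be deactivated by the amine or by chelation of the amide carbonyl. The allyl double bond may migrate into conjugation with the arene, and homodimerisation may compete.
Fallback (sets out from 16, returns at 18): the alkene is cleaved instead of exchanged. Lemieux–Johnson oxidation (OsO4 cat., NaIO4, 2,6-lutidine, dioxane–water) passes through vicinal diol F10 to arylacetaldehyde F11. A Horner–Wadsworth–Emmons reaction with diethyl [2-(diethylamino)-2-oxoethyl]phosphonate (LiCl, DBU, MeCN) then gives E-enamide 18. Should the double bond drift towards the arene under base, the isomer still gives the same dienolate 21.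

Further compounds
F1 | step 12 | 1-{6-[(2S)-2-(dibenzylamino)propyl]-2,4-dihydroxy-3-iodophenyl}ethan-1-one | CC(=O)c1c(O)c(I)c(O)cc1C[C@H](C)N(Cc1ccccc1)Cc1ccccc1
F2 | step 12 | 1-{4-(benzyloxy)-6-[(2S)-2-(dibenzylamino)propyl]-2-hydroxy-3-iodophenyl}ethan-1-one | CC(=O)c1c(O)c(I)c(OCc2ccccc2)cc1C[C@H](C)N(Cc1ccccc1)Cc1ccccc1
F3 | step 12 | 1-{4-(benzyloxy)-6-[(2S)-2-(dibenzylamino)propyl]-3-iodo-2-methoxyphenyl}ethan-1-one | COc1c(I)c(OCc2ccccc2)cc(C[C@H](C)N(Cc2ccccc2)Cc2ccccc2)c1C(C)=O
F4 | step 12 | (2S)-N,N-dibenzyl-1-[5-(benzyloxy)-4-iodo-3-methoxy-2-(2-methyl-1,3-dioxolan-2-yl)phenyl]propan-2-amine | COc1c(I)c(OCc2ccccc2)cc(C[C@H](C)N(Cc2ccccc2)Cc2ccccc2)c1C1(C)OCCO1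
F5 | step 12 | lithium dienolate of N,N-diethylbut-2-enamide | C=CC=C([O-])N(CC)CC.[Li+]
F6 | step 12 | 8-(benzyloxy)-6-methylnaphthalen-1-ol | Cc1cc(OCc2ccccc2)c2c(O)cccc2c1
F7 | step 12 | 8-(benzyloxy)-4-bromo-6-methylnaphthalen-1-ol | Cc1cc(OCc2ccccc2)c2c(O)ccc(Br)c2c1
F8 | step 12 | 5-(benzyloxy)-1-bromo-4-methoxy-7-methylnaphthalene | COc1ccc(Br)c2cc(C)cc(OCc3ccccc3)c12
F9 | step 12 | 2-[5-(benzyloxy)-4-methoxy-7-methylnaphthalen-1-yl]-4,4,5,5-tetramethyl-1,3,2-dioxaborolane | COc1ccc(B2OC(C)(C)C(C)(C)O2)c2cc(C)cc(OCc3ccccc3)c12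
F0 | step 9 | none | none
F10 | step 10 | 3-{6-(benzyloxy)-4-[(2S)-2-(dibenzylamino)propyl]-2-methoxy-3-(2-methyl-1,3-dioxolan-2-yl)phenyl}propane-1,2-diol (carbinol centre unassigned) | COc1c(C2(C)OCCO2)c(C[C@H](C)N(Cc2ccccc2)Cc2ccccc2)cc(OCc2ccccc2)c1CC(O)CO
F11 | step 10 | {6-(benzyloxy)-4-[(2S)-2-(dibenzylamino)propyl]-2-methoxy-3-(2-methyl-1,3-dioxolan-2-yl)phenyl}acetaldehyde | COc1c(C2(C)OCCO2)c(C[C@H](C)N(Cc2ccccc2)Cc2ccccc2)cc(OCc2ccccc2)c1CC=O
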